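(The data stem from a simulated flask with constants of no real substance, and the scatter is random.)

I nearly took the reading at the asked time for the place where a flask stops.

| setting | beta | epsilon | gamma | zeta | south-east | north-east | west | south |
|---|---|---|---|---|---|---|---|---|
| substrate | 0.050 M | 0.050 M | 0.050 M | 0.050 M | 0.050 M (fed, over 12 min) | 0.050 M | 0.050 M | 0.050 M |
| reagent | 0.060 M | 0.084 M | 0.13 M | 0.060 M | 0.0600 M | 0.0600 M (fed, over 12 min) | 0.0600 M | 0.0600 M (fed, over 80 s) |
| free catalyst | 50 µM | 50 µM | 50 µM | 100 µM | 50 µM | 50 µM | 50 µM | 50 µM |
| remark | run made earlier | run made earlier | run made earlier | run made earlier | all else is in the flask from the start; the feed brings no volume worth counting | all else is in the flask from the start; the feed brings no volume worth counting | everything together at the start | all else is in the flask from the start; the feed brings no volume worth counting |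
| time |  |  |  |  | 15 min | 15 min | 15 min | 15 min |

- beta (time / min: target / %): 0.667: 3.1; 1.00: 5.3; 1.50: 8.6; 2.50: 18.0; 4.00: 30.0; 6.00: 42.0; 10.0: 60.0
- epsilon (time / min: target / %): 2.50: 20.7; 5.00: 42.6; 8.00: 60.6; 10.0: 68.5; 12.0: 72.4; 15.0: 76.8; 20.0: 79.8
- gamma (time / min: target / %): 2.50: 24.5; 5.00: 47.8; 8.00: 64.0; 10.0: 68.8; 12.0: 70.9; 15.0: 72.9; 20.0: 73.2
- zeta (time / min: target / %): 1.33: 19.4; 2.50: 38.3; 5.00: 64.3; 10.0: 84.5; 20.0: 91.2

(each reading ± 0.3 percentage points)

- the flask that comes out highest in amount of target, in percent of the substrate charged, or "all alike" when all lie within 1.5 percentage points (south-east / north-east / west / south / all alike)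
- target at the end, in percent of the substrate charged, south-east
- target at the end, in percent of the substrate charged, north-east
- target at the end, in percent of the substrate charged, west
- target at the end, in percent of the substrate charged, south

- what was read earlier has a scatter of 0.3 percentage points, one standard deviation

So I asked first what the end state must be, and which given numbers it leans on. The time 15 min, the feed times 12 min and 80 s and the free catalyst 50 µM change how far a flask has got, but none of them enters the balance. The two charges do. I assumed one reagent per substrate by any path, and substrate was the limiting reagent, 0.050 M against 0.0600 M. On that balance, epsilon's 0.084 M of reagent leaves 40.5% of its charge unused. For the flasks asked about I got 16.7%: this is the reagent floor f, the part of the reagent charge left once the substrate has been used up. With both charges fully in the flask it also reads backward: reagent left above f, multiplied by cB/cA (charges of reagent and substrate), gives the part of the substrate charge, free or held as an intermediate, still to take up reagent. My reckoning gave no yield at 15 min, and the yields below are the forecast's.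

The forecast named west highest, with south-east 35%, north-east 63%, west 73.5% and south 72.5%, and it read the plateaus of the earlier runs as a sign that “reagent kills catalyst that substrate isn't protecting”.

South came out highest at 74.6%, then west 72.2%, north-east 68.1% and south-east 57.2%.

    free catalyst + open intermediate ⇌ catalyst intermediate (K = 51.0 /M, k = 200 /M/s)
    substrate + reagent → uncatalysed product (k = 0.0250 /M/s)
    reagent + catalyst intermediate → free catalyst + target (k = 86.0 /M/s)
    substrate + free catalyst → free catalyst + open intermediate (k = 190 /M/s)

South and south-east were still moving at 15 min. South held 28.0% of its reagent, which by the floor leaves 13.6% of the substrate charge still to take up reagent, and by 150 min its target had gone from 74.6% to 88.2%. South-east held 42%, which leaves 30.7% of the substrate charge still to take up reagent. By 150 min its reagent stood at 16.7% and its target at 87.5%.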